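**Proposal: (3S)-7-hydroxy-3-(8-hydroxy-2,2-dimethyl-2H-chromen-6-yl)-5-methoxychroman-4-one (19) by a stereoconvergent nickel-catalysed union of its two halves at C3**

## Analysis of the target

The target 19 is an isoflavanone. Numbering used here: the chromanone is O1, C2, C3, C4, C4a, C5–C8, C8a (ring A is the benzene ring, ring C the dihydropyranone). The 2,2-dimethyl-2H-chromene carries primed locants O1', C2'–C8a' (ring B is its benzene ring, ring D its pyran ring). Ring A bears 5-OMe and 7-OH, ring B bears 8'-OH, and the two halves are joined by the C3–C6' bond.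

C3 is the only stereocentre and is S (priorities C4 > C2 > C6' > H). It is tertiary, benzylic and alpha to the C4 ketone, so its C–H is acidic and the configuration is lost by enolisation with base and, more slowly, with acid. No second stereocentre exists to relay or repair this configuration, so it must be set by a catalyst and then kept under near-neutral conditions to the end.

That same lability is the feature the strategy uses: a centre that is planarised so easily can be made from a racemate by a stereoconvergent step that forms the C3–C6' bond itself.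

Sensitive groups:
- the C3'=C4' alkene of ring D (hydrogenation, electrophilic halogen, peracids, strong acid);
- the 8'-OH of an ortho-alkoxyphenol (oxidation);
- the 7-OH, a vinylogous acid para to C4=O;
- the 5-OMe peri to the carbonyl (cleaved by boron and aluminium halides);
- the electron-rich ring A (nuclear halogenation).

Ring A also needs O5 (methyl) told apart from O7 (free). The difficulty is therefore threefold: join the halves at the labile centre, set that centre, and unmask two phenols without base, hydrogen or strong Lewis acid.

## Retrosynthetic reasoning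

**19 from 18 (O–Si bonds).** Both phenols are carried as triisopropylsilyl ethers in 18. Buffered fluoride is the one deprotection that leaves C3–H, the C3'=C4' alkene and 5-OMe alone, so the last step only has to cleave two O–Si bonds.

**18 from 8 and 17 (C3–C6' bond, key disconnection).** This bond is both the link between the two aromatic halves and a bond at the stereocentre. Cutting it gives the racemic bromo ketone 8 and the achiral arylzinc iodide 17, two fragments of similar size. The forward reaction is a nickel-catalysed stereoconvergent Negishi arylation: both enantiomers of 8 pass through one planar C3 radical, and a chiral ligand on nickel decides the configuration as the bond forms. The medium contains no alkoxide or amide base, so the product centre should survive. Cuts at C4–C4a or O1–C2 were not chosen because they leave the stereochemical problem untouched.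

**17 from 15 via 16 (C–Zn, C–Mg, C–Br).** The arylzinc comes from the aryl bromide 15 by magnesium insertion to 16 and transmetalation. Both ortho positions of the metal-bearing carbon (C5', C7') carry hydrogen.

**15 from 14; 14 from 10 and 11 via 12 and 13 (O–Si; C3'–C4' and O1'–C2' of ring D).** Ring D is built on a salicylaldehyde. Addition of the alkenyl Grignard reagent 11 to aldehyde 10 gives the allylic alcohol 12. Dehydration gives the ortho-quinone methide 13, and oxa-6π electrocyclisation closes O1'–C2' to give 14. The positions of Br (C6') and the free OH (C8') are fixed by the substitution pattern of the aldehyde, so the regiochemical question of a catechol annulation does not arise.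

**10 from 9 (O–Me).** The methyl ether of the commercial aldehyde 9 is cleaved at the outset, where a boron halide meets neither the ring D alkene nor the 5-OMe of ring A.

**8 from 6 via 7 (C3–Br).** Bromine is introduced through the silyl enol ether 7, which directs the electrophile to C3 and away from ring A. A racemate is all that is needed.

**6 from 5 from 4 (O5–Me, O7–Si).** The hydrogen bond from 5-OH to C4=O makes 7-OH the more reactive phenol, so silylation comes first at O7 and methylation second at O5.

**4 from 1 and 2 via 3 (C4–C4a and O1–C2).** Friedel–Crafts acylation of symmetric 1 with the acid 2 gives 3 without regiochemical ambiguity. Intramolecular O-alkylation then closes ring C.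

## Alternatives that were turned down

**Alternative 1: isoflavone, then asymmetric reduction (the textbook route).**
- Disconnection: C3–C6' at the sp2 level, with C3 set afterwards.
- Forward: Suzuki coupling of the 3-iodochromone A1 with the pinacol boronate A2 (made from 15) gives the isoflavone A3. The key step is a catalyst-controlled reduction of C2=C3 of A3 to 18.
- Why turned down:
  - Hydrogen-based asymmetric hydrogenation must distinguish C2=C3 from the C3'=C4' alkene of ring D.
  - Hydride conjugate reduction creates C3 only in a later protonation that the catalyst does not control.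
  - Transfer hydrogenation runs on to the C4 alcohol and needs a re-oxidation.
  - Bond and stereocentre are thus made in two or three separate operations around C3, where step 8 needs one.
  - A1 cannot be made from 6 in one step and needs a ring A sequence of its own.

**Alternative 2: decarboxylative asymmetric protonation.**
- Disconnection: C3–H, with C3–C6' made earlier at a quaternary stage.
- Forward: acylation of 6 gives the allyl beta-keto ester A4. Arylation with the aryllead triacetate A5 gives the racemic quaternary ester A6. The key step is Pd2(dba)3 with a chiral phosphinooxazoline and Meldrum's acid, which removes the allyl carboxylate from A6 and protonates the palladium enolate to 18.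
- Why turned down:
  - It is stereoconvergent like the chosen route, but the key step forms no skeletal bond, and its precursor A6 is larger than its product.
  - A5 must be made with Pb(OAc)4, an oxidant of tetravalent lead that also attacks the electron-rich C3'=C4' alkene.
  - A4 needs a strong base on a chromanone whose enolate can open by beta-elimination of the O1 phenoxide.
  - Three steps (acylation, arylation, decarboxylation) do what step 8 does in one.

**Alternative 3: single-carbon insertion into a benzofuranone.**
- Disconnection: C3 is inserted as a CH–aryl unit between C4 and C2.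
- Forward: the benzofuran-3(2H)-one A7 and the aryldiazomethane A8, with Sc(OTf)3 and a chiral ligand, undergo asymmetric ring expansion; migration of the O-bearing CH2 would give 18 directly.
- Why turned down:
  - The two carbons flanking the carbonyl of A7 compete. The oxygen-substituted CH2 is a poor migrating group, and the trioxygenated aryl carbon of ring A is a good one. The expected product is therefore the 4-aryl-chroman-3-one A9, which has the wrong skeleton.
  - A8 is an electron-rich, unstable diazo compound.
  - The new centre would sit next to a Lewis acid that promotes enolisation.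

Key step: step 8

Assumption: the sense of induction of the NiCl2·glyme/pybox catalyst on a ring-fused bromo ketone cannot be derived from the acyclic cases; the ligand antipode that leads to 3S is fixed in a first run, both antipodes being equally accessible.

## Route

Step 1
Reactants: 1 phloroglucinol (benzene-1,3,5-triol); 2 3-chloropropanoic acid
Product: 4 5,7-dihydroxychroman-4-one, via aryl chloroethyl ketone 3 (not isolated)
Conditions: TfOH, 80 °C; then 2 M aq NaOH, 0 °C → rt; HCl work-up
Reagents that add atoms: none
Why: Friedel–Crafts acylation of the symmetric, highly activated ring gives a single mono-ketone 3; base then closes ring C by intramolecular O-alkylation of an ortho phenoxide (6-exo-tet, or elimination and oxa-Michael addition). No stereocentre is formed.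

Step 2
Reactants: 4 5,7-dihydroxychroman-4-one
Product: 5 5-hydroxy-7-[(triisopropylsilyl)oxy]chroman-4-one
Conditions: TIPSCl (1.05 equiv), imidazole, DMF, 0 °C
Reagents that add atoms: chlorotriisopropylsilane (TIPSCl), CC(C)[Si](Cl)(C(C)C)C(C)C
Why: Imidazole-mediated silylation; 5-OH is locked in a hydrogen bond to C4=O and is far less nucleophilic, so only O7 should react.

Step 3
Reactants: 5 5-hydroxy-7-[(triisopropylsilyl)oxy]chroman-4-one
Product: 6 5-methoxy-7-[(triisopropylsilyl)oxy]chroman-4-one
Conditions: MeI, Ag2O, DMF, rt, dark
Reagents that add atoms: iodomethane (MeI), CI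
Why: Purdie–Kuhn methylation; silver oxide activates MeI towards the chelated 5-OH without the carbonate or hydroxide bases that would attack the para-acyl aryl silyl ether at O7.

Step 4
Reactants: 6 5-methoxy-7-[(triisopropylsilyl)oxy]chroman-4-one
Product: 8 rac-3-bromo-5-methoxy-7-[(triisopropylsilyl)oxy]chroman-4-one, via trimethylsilyl enol ether 7 (not isolated)
Conditions: LiN(SiMe3)2, TMSCl (in situ quench), THF, −78 °C; then NBS, −78 → −40 °C; cold aq NaHCO3/Na2S2O3
Reagents that add atoms: N-bromosuccinimide (NBS), O=C1CCC(=O)N1Br
Why: Regiospecific alpha-bromination through the silyl enol ether; the enolate can form only at C3, its immediate silylation prevents ring opening by beta-elimination of the O1 phenoxide, and 7 is far more nucleophilic towards NBS than ring A. C3 is formed racemic, which is what step 8 requires.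

Step 5
Reactants: 9 5-bromo-2-hydroxy-3-methoxybenzaldehyde
Product: 10 5-bromo-2,3-dihydroxybenzaldehyde
Conditions: BBr3, CH2Cl2, −78 °C → rt; H2O
Reagents that add atoms: none
Why: Lewis-acid cleavage of the aryl methyl ether, placed first because BBr3 would later be incompatible with the ring D alkene and with 5-OMe of ring A.

Step 6
Reactants: 10 5-bromo-2,3-dihydroxybenzaldehyde; 11 (2-methylprop-1-en-1-yl)magnesium bromide
Product: 14 6-bromo-2,2-dimethyl-2H-chromen-8-ol, via allylic alcohol 12 (not isolated), via ortho-quinone methide 13 (not isolated)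
Conditions: 11 (3.5 equiv), THF, 0 °C → rt; aq NH4Cl; then PPTS (cat.), toluene, 80 °C
Reagents that add atoms: none
Why: Grignard 1,2-addition to the aldehyde after deprotonation of both phenols, then acid-catalysed dehydration of 12 to 13 and oxa-6π electrocyclisation, which closes ring D. Only the OH ortho to the side chain can form 13, so Br ends at C6' and the free OH at C8'; the stereocentre of 12 is destroyed.

Step 7
Reactants: 14 6-bromo-2,2-dimethyl-2H-chromen-8-ol
Product: 15 [(6-bromo-2,2-dimethyl-2H-chromen-8-yl)oxy]triisopropylsilane
Conditions: TIPSCl, imidazole, DMF, rt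
Reagents that add atoms: chlorotriisopropylsilane (TIPSCl), CC(C)[Si](Cl)(C(C)C)C(C)C
Why: Standard phenol silylation; the bulky silyl ether tolerates magnesium insertion and sits meta to the future carbon–metal bond, so no silyl migration to carbon can occur.

Step 8
Reactants: 15 [(6-bromo-2,2-dimethyl-2H-chromen-8-yl)oxy]triisopropylsilane; 8 rac-3-bromo-5-methoxy-7-[(triisopropylsilyl)oxy]chroman-4-one
Product: 18 (3S)-3-{2,2-dimethyl-8-[(triisopropylsilyl)oxy]-2H-chromen-6-yl}-5-methoxy-7-[(triisopropylsilyl)oxy]chroman-4-one, via arylmagnesium bromide 16 (not isolated), via arylzinc iodide 17 (not isolated)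
Conditions: Mg, THF, 50 °C; ZnI2, THF, 0 °C; then 17 (1.3 equiv) added to 8, NiCl2·glyme (5 mol%), 2,6-bis[(4S,5R)-4,5-diphenyl-4,5-dihydrooxazol-2-yl]pyridine (6.5 mol%; antipode if the sense of induction demands it), glyme/THF, −30 °C; aq NH4Cl at −30 °C
Reagents that add atoms: none
Why: Proposed new method: the closest known reaction type is the nickel/pybox-catalysed stereoconvergent Negishi arylation of racemic acyclic alpha-bromo ketones with arylzinc iodides at low temperature, which gives base-sensitive tertiary alpha-aryl ketones but has not been shown on a ring-fused 3-bromochroman-4-one; it should transfer because the stereo-erasing event is the same. Mechanism: an aryl–nickel species of monovalent nickel, formed from NiCl2·glyme, the ligand and 17, abstracts bromine from either enantiomer of 8 to give one planar, carbonyl-stabilised C3 radical, which is captured by the aryl complex of divalent nickel to give an aryl(enolyl) complex of trivalent nickel that reductively eliminates the C3–C6' bond. No ring is closed; the step joins ring C to ring B and so completes the carbon skeleton from two halves of similar size. The single new stereocentre C3 is controlled only by the C2-symmetric pybox ligand on nickel, which differentiates the two faces of the C3 radical or enolate during capture and reductive elimination; with no other stereocentre in 8 or 17 there is no matched or mismatched case. Cross-coupling must win over loss of HBr to the chromone, which is secured by the low basicity of 17, the absence of any alkoxide or amide base and the temperature of −30 °C. The product must not enolise, which the same near-neutral medium and the cold quench secure. Chemoselectivity for C3–Br over the ketone, the aryl silyl ethers and the C3'=C4' alkene follows from the low reactivity of arylzinc halides towards these groups, and the hydrogens at C5' and C7' keep transmetalation and reductive elimination unhindered.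

Step 9
Reactants: 18 (3S)-3-{2,2-dimethyl-8-[(triisopropylsilyl)oxy]-2H-chromen-6-yl}-5-methoxy-7-[(triisopropylsilyl)oxy]chroman-4-one
Product: 19 (3S)-7-hydroxy-3-(8-hydroxy-2,2-dimethyl-2H-chromen-6-yl)-5-methoxychroman-4-one
Conditions: TBAF, AcOH (1:1, 2.5 equiv each), THF, 0 °C
Reagents that add atoms: none
Why: Fluoride-induced cleavage of both aryl silyl ethers; acetic acid keeps the medium from becoming basic enough to enolise C3, and the alkene and 5-OMe are inert to these conditions.

## Compound list

1 | phloroglucinol (benzene-1,3,5-triol) | Oc1cc(O)cc(O)c1 | starting material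
2 | 3-chloropropanoic acid | OC(=O)CCCl | starting material
3 | 3-chloro-1-(2,4,6-trihydroxyphenyl)propan-1-one | O=C(CCCl)c1c(O)cc(O)cc1O | intermediate
4 | 5,7-dihydroxychroman-4-one | O=C1CCOc2cc(O)cc(O)c12 | intermediate
5 | 5-hydroxy-7-[(triisopropylsilyl)oxy]chroman-4-one | O=C1CCOc2cc(O[Si](C(C)C)(C(C)C)C(C)C)cc(O)c12 | intermediate
6 | 5-methoxy-7-[(triisopropylsilyl)oxy]chroman-4-one | COc1cc(O[Si](C(C)C)(C(C)C)C(C)C)cc2OCCC(=O)c12 | intermediate
7 | 5-methoxy-7-[(triisopropylsilyl)oxy]-4-[(trimethylsilyl)oxy]-2H-chromene | COc1cc(O[Si](C(C)C)(C(C)C)C(C)C)cc2OCC=C(O[Si](C)(C)C)c12 | intermediate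
8 | rac-3-bromo-5-methoxy-7-[(triisopropylsilyl)oxy]chroman-4-one (racemic) | COc1cc(O[Si](C(C)C)(C(C)C)C(C)C)cc2OCC(Br)C(=O)c12 | intermediate
9 | 5-bromo-2-hydroxy-3-methoxybenzaldehyde | COc1cc(Br)cc(C=O)c1O | starting material
10 | 5-bromo-2,3-dihydroxybenzaldehyde | Oc1cc(Br)cc(C=O)c1O | intermediate
11 | (2-methylprop-1-en-1-yl)magnesium bromide | CC(C)=C[Mg]Br | starting material
12 | rac-5-bromo-3-(1-hydroxy-3-methylbut-2-en-1-yl)benzene-1,2-diol (racemic) | CC(C)=CC(O)c1cc(Br)cc(O)c1O | intermediate
13 | 4-bromo-2-hydroxy-6-(3-methylbut-2-en-1-ylidene)cyclohexa-2,4-dien-1-one | CC(C)=CC=C1C=C(Br)C=C(O)C1=O | intermediate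
14 | 6-bromo-2,2-dimethyl-2H-chromen-8-ol | CC1(C)C=Cc2cc(Br)cc(O)c2O1 | intermediate
15 | [(6-bromo-2,2-dimethyl-2H-chromen-8-yl)oxy]triisopropylsilane | CC1(C)C=Cc2cc(Br)cc(O[Si](C(C)C)(C(C)C)C(C)C)c2O1 | intermediate
16 | {2,2-dimethyl-8-[(triisopropylsilyl)oxy]-2H-chromen-6-yl}magnesium bromide | CC1(C)C=Cc2cc([Mg]Br)cc(O[Si](C(C)C)(C(C)C)C(C)C)c2O1 | intermediate
17 | {2,2-dimethyl-8-[(triisopropylsilyl)oxy]-2H-chromen-6-yl}zinc iodide | CC1(C)C=Cc2cc([Zn]I)cc(O[Si](C(C)C)(C(C)C)C(C)C)c2O1 | intermediate
18 | (3S)-3-{2,2-dimethyl-8-[(triisopropylsilyl)oxy]-2H-chromen-6-yl}-5-methoxy-7-[(triisopropylsilyl)oxy]chroman-4-one | COc1cc(O[Si](C(C)C)(C(C)C)C(C)C)cc2c1C(=O)[C@@H](c1cc(O[Si](C(C)C)(C(C)C)C(C)C)c3c(c1)C=CC(C)(C)O3)CO2 | intermediate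
19 | (3S)-7-hydroxy-3-(8-hydroxy-2,2-dimethyl-2H-chromen-6-yl)-5-methoxychroman-4-one | COc1cc(O)cc2c1C(=O)[C@@H](c1cc(O)c3c(c1)C=CC(C)(C)O3)CO2 | target

## Step count and risk

Total: 9 steps. Longest linear sequence: 6 steps (steps 1, 2, 3, 4, 8, 9). The ring B/D branch is 5 steps (steps 5, 6, 7, 8, 9).

**Step 8 (key step, proposed new method).**
- Most likely failures: loss of HBr from 8 (dehydrobromination, or beta-hydride elimination from a C3–nickel species) outrunning the coupling; and poor facial selectivity, because the ring-locked enolate geometry of 8 differs from that of the acyclic substrates on which the catalyst class is proven. Enolisation during work-up is a lesser risk.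
- Fallback (known chemistry, reversed polarity at C3): set out from 6 and 15.
  - Palladium-catalysed ketone alpha-arylation (Pd2(dba)3, P(t-Bu)3, NaOt-Bu, toluene, 60 °C) should give racemic 3-{2,2-dimethyl-8-[(triisopropylsilyl)oxy]-2H-chromen-6-yl}-5-methoxy-7-[(triisopropylsilyl)oxy]chroman-4-one F1.
  - Asymmetric transfer hydrogenation with dynamic kinetic resolution (RuCl(p-cymene)[(S,S)-TsDPEN], HCO2H/Et3N, 40 °C) reduces one enantiomer while the amine keeps C3 equilibrating. It is expected to give the cis alcohol (3S,4S)-3-{2,2-dimethyl-8-[(triisopropylsilyl)oxy]-2H-chromen-6-yl}-5-methoxy-7-[(triisopropylsilyl)oxy]chroman-4-ol F2; this catalyst type does not reduce the ring D alkene.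
  - Oxidation with Dess–Martin periodinane (NaHCO3, CH2Cl2, 0 °C) returns the ketone without touching C3 and rejoins the route at 18.

**Step 3.**
- Most likely failure: loss of the silyl group from O7 followed by methylation at the wrong oxygen, or incomplete methylation of the chelated 5-OH.
- Fallback: set out from 4.
  - Selective benzylation (BnBr, K2CO3, acetone) gives 7-(benzyloxy)-5-hydroxychroman-4-one F3.
  - Forcing methylation (MeI, K2CO3, DMF) gives 7-(benzyloxy)-5-methoxychroman-4-one F4.
  - Hydrogenolysis (H2, Pd/C, EtOAc; no alkene is present in this fragment) gives 7-hydroxy-5-methoxychroman-4-one F5.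
  - Silylation (TIPSCl, imidazole) rejoins the route at 6.

**Step 6.**
- Most likely failure: incomplete addition because the magnesium salt of the doubly deprotonated catechol aldehyde is poorly soluble; air oxidation of the catechol; or oligomerisation of the ortho-quinone methide before it cyclises.
- Fallback: set out from 9 and keep the methyl ether through ring D formation.
  - 11 (2.2 equiv) gives rac-4-bromo-2-(1-hydroxy-3-methylbut-2-en-1-yl)-6-methoxyphenol F6.
  - The same cyclodehydration gives 6-bromo-8-methoxy-2,2-dimethyl-2H-chromene F7.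
  - Nucleophilic demethylation (NaSEt, DMF, 110 °C), to which the alkene and the aryl bromide are inert, rejoins the route at 14.

**Step 4.**
- Most likely failure: competing electrophilic bromination of ring A at C6 or C8, a second bromination at C3, or loss of HBr on work-up.
- Fallback (no electrophilic bromine): set out from 6.
  - Rubottom oxidation (enol silane 7 as in step 4, then mCPBA, mild acidic work-up) gives rac-3-hydroxy-5-methoxy-7-[(triisopropylsilyl)oxy]chroman-4-one F8.
  - Mesylation (MsCl, Et3N, 0 °C) gives rac-5-methoxy-4-oxo-7-[(triisopropylsilyl)oxy]chroman-3-yl methanesulfonate F9.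
  - Displacement with LiBr (acetone, rt) rejoins the route at 8.

## Further compounds

F1 | step 8 | rac-3-{2,2-dimethyl-8-[(triisopropylsilyl)oxy]-2H-chromen-6-yl}-5-methoxy-7-[(triisopropylsilyl)oxy]chroman-4-one (racemic) | COc1cc(O[Si](C(C)C)(C(C)C)C(C)C)cc2c1C(=O)C(c1cc(O[Si](C(C)C)(C(C)C)C(C)C)c3c(c1)C=CC(C)(C)O3)CO2
F2 | step 8 | (3S,4S)-3-{2,2-dimethyl-8-[(triisopropylsilyl)oxy]-2H-chromen-6-yl}-5-methoxy-7-[(triisopropylsilyl)oxy]chroman-4-ol | COc1cc(O[Si](C(C)C)(C(C)C)C(C)C)cc2c1[C@@H](O)[C@@H](c1cc(O[Si](C(C)C)(C(C)C)C(C)C)c3c(c1)C=CC(C)(C)O3)CO2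
F3 | step 3 | 7-(benzyloxy)-5-hydroxychroman-4-one | O=C1CCOc2cc(OCc3ccccc3)cc(O)c12
F4 | step 3 | 7-(benzyloxy)-5-methoxychroman-4-one | COc1cc(OCc2ccccc2)cc2OCCC(=O)c12
F5 | step 3 | 7-hydroxy-5-methoxychroman-4-one | COc1cc(O)cc2OCCC(=O)c12
F6 | step 6 | rac-4-bromo-2-(1-hydroxy-3-methylbut-2-en-1-yl)-6-methoxyphenol (racemic) | COc1cc(Br)cc(C(O)C=C(C)C)c1O
F7 | step 6 | 6-bromo-8-methoxy-2,2-dimethyl-2H-chromene | COc1cc(Br)cc2C=CC(C)(C)Oc12
F8 | step 4 | rac-3-hydroxy-5-methoxy-7-[(triisopropylsilyl)oxy]chroman-4-one (racemic) | COc1cc(O[Si](C(C)C)(C(C)C)C(C)C)cc2OCC(O)C(=O)c12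
F9 | step 4 | rac-5-methoxy-4-oxo-7-[(triisopropylsilyl)oxy]chroman-3-yl methanesulfonate (racemic) | COc1cc(O[Si](C(C)C)(C(C)C)C(C)C)cc2OCC(OS(C)(=O)=O)C(=O)c12
A1 | alternative 1 | 3-iodo-5-methoxy-7-[(triisopropylsilyl)oxy]-4H-chromen-4-one | COc1cc(O[Si](C(C)C)(C(C)C)C(C)C)cc2occ(I)c(=O)c12
A2 | alternative 1 | {[2,2-dimethyl-6-(4,4,5,5-tetramethyl-1,3,2-dioxaborolan-2-yl)-2H-chromen-8-yl]oxy}triisopropylsilane | CC1(C)C=Cc2cc(B3OC(C)(C)C(C)(C)O3)cc(O[Si](C(C)C)(C(C)C)C(C)C)c2O1
A3 | alternative 1 | 3-{2,2-dimethyl-8-[(triisopropylsilyl)oxy]-2H-chromen-6-yl}-5-methoxy-7-[(triisopropylsilyl)oxy]-4H-chromen-4-one | COc1cc(O[Si](C(C)C)(C(C)C)C(C)C)cc2occ(-c3cc(O[Si](C(C)C)(C(C)C)C(C)C)c4OC(C)(C)C=Cc4c3)c(=O)c12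
A4 | alternative 2 | rac-allyl 5-methoxy-4-oxo-7-[(triisopropylsilyl)oxy]chroman-3-carboxylate (racemic) | COc1cc(O[Si](C(C)C)(C(C)C)C(C)C)cc2OCC(C(=O)OCC=C)C(=O)c12
A5 | alternative 2 | {2,2-dimethyl-8-[(triisopropylsilyl)oxy]-2H-chromen-6-yl}lead triacetate | CC(=O)O[Pb](OC(C)=O)(OC(C)=O)c1cc(O[Si](C(C)C)(C(C)C)C(C)C)c2OC(C)(C)C=Cc2c1
A6 | alternative 2 | rac-allyl 3-{2,2-dimethyl-8-[(triisopropylsilyl)oxy]-2H-chromen-6-yl}-5-methoxy-4-oxo-7-[(triisopropylsilyl)oxy]chroman-3-carboxylate (racemic) | COc1cc(O[Si](C(C)C)(C(C)C)C(C)C)cc2OCC(C(=O)OCC=C)(c3cc(O[Si](C(C)C)(C(C)C)C(C)C)c4OC(C)(C)C=Cc4c3)C(=O)c12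
A7 | alternative 3 | 4-methoxy-6-[(triisopropylsilyl)oxy]benzofuran-3(2H)-one | COc1cc(O[Si](C(C)C)(C(C)C)C(C)C)cc2OCC(=O)c12
A8 | alternative 3 | {[6-(diazomethyl)-2,2-dimethyl-2H-chromen-8-yl]oxy}triisopropylsilane | [N-]=[N+]=Cc1cc(O[Si](C(C)C)(C(C)C)C(C)C)c2OC(C)(C)C=Cc2c1
A9 | alternative 3 | 4-{2,2-dimethyl-8-[(triisopropylsilyl)oxy]-2H-chromen-6-yl}-5-methoxy-7-[(triisopropylsilyl)oxy]chroman-3-one | COc1cc(O[Si](C(C)C)(C(C)C)C(C)C)cc2OCC(=O)C(c3cc(O[Si](C(C)C)(C(C)C)C(C)C)c4OC(C)(C)C=Cc4c3)c12
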